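**Plan**
Locants: unprimed = the dihydrobenzofuran carrying the styryl arm (unit A); primed = the one carrying the 3,5-dihydroxyphenyl group (unit B). Cuts, in order: seven O–Si bonds, the outer stilbene C=C, C3–C3a and O1–C2, the inner stilbene C=C, C3'–C3a' and O1'–C2'.
Enabling feature: in both units the fusion carbon C3a (C3a') lies between the oxygen-bearing ring carbons C4 and C7a, with the carbon substituent at C6 para to it. This is the pattern of C2 in a 5-carboxycyclohexane-1,3-dione. C2–C3 with their two aryl groups are the alkene carbons of a resveratrol-type E-stilbene.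
Forward: silylated resveratrol and a 2-diazo-1,3-dione close the dihydrofuran ring of unit B. Dehydrogenation makes its benzo ring, and ester → aldehyde → olefination gives a new stilbene. The same operations build unit A and the outer styryl arm, and fluoride then frees the seven phenols.
Stereochemistry: C3' and C3 come from alkene-face selection by the two antipodes of dirhodium tetrakis[N-phthaloyl-tert-leucinate]. C2' and C2 come from trans-selective stepwise ring closure, and both alkenes from E-selective olefination. Because the units have opposite configuration, leakage in either annulation appears as a separable diastereomer.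

Key step: step 3

Abbreviations: TBS = tert-butyldimethylsilyl; TBSO = tert-butyldimethylsilyloxy; UB = (2S,3S)-3-[3,5-bis(TBSO)phenyl]-4-(TBSO)-2-[4-(TBSO)phenyl]-2,3-dihydrobenzofuran-6-yl.
Assumption: the sense of induction of Rh2(PTTL)4 towards a stilbene cannot be derived from precedent. The ligand set that leads to the (2S,3S) unit is assigned from the first annulation, and its mirror image is taken for the (2R,3R) unit.
Assumption: compounds 3 and 13 are treated as catalogue compounds.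

**Step 1**
Reactants: 1 resveratrol [(E)-5-(4-hydroxystyryl)benzene-1,3-diol]
Product: 2 (E)-3,4',5-tris(TBSO)stilbene
Conditions: TBSCl (3.6 equiv), imidazole (7 equiv), DMF, rt
Reagents that add atoms: tert-butyldimethylsilyl chloride, CC(C)(C)[Si](C)(C)Cl
Why: Imidazole-promoted O-silylation of phenols is routine, and silyl ethers are preferred to methyl ethers because they keep the rings electron-rich, shield them sterically and leave at the end with fluoride instead of a Lewis acid that would endanger the benzylic C2–O bonds.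

**Step 2**
Reactants: 3 methyl 3,5-dioxocyclohexane-1-carboxylate; 4 4-acetamidobenzenesulfonyl azide
Product: 5 methyl 4-diazo-3,5-dioxocyclohexane-1-carboxylate
Conditions: Et3N (1.2 equiv), MeCN, 0 °C to rt
Reagents that add atoms: 4-acetamidobenzenesulfonyl azide (4), CC(=O)Nc1ccc(cc1)S(=O)(=O)N=[N+]=[N-]
Why: Regitz diazo transfer to the doubly activated C4 methylene of a cyclic 1,3-dione needs only a mild amine base, and the sulfonamide left from 4 is removed by filtration and washing.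

**Step 3**
Reactants: 5 methyl 4-diazo-3,5-dioxocyclohexane-1-carboxylate; 2 (E)-3,4',5-tris(TBSO)stilbene
Product: 6 methyl (2S,3S)-3-[3,5-bis(TBSO)phenyl]-2-[4-(TBSO)phenyl]-4-oxo-2,3,4,5,6,7-hexahydrobenzofuran-6-carboxylate (both C6 epimers)
Conditions: Rh2(PTTL)4 (2 mol %, the enantiomer that gives the 2S,3S unit), 2 (2 equiv), 5 added by syringe pump over 6 h, PhF, 4 Å MS, 60 °C
Reagents that add atoms: none
Why: Proposed new method: N2 loss from 5 on the divalent rhodium dimer gives a diacyl carbenoid electrophilic enough to be attacked by the alkene of 2 through the carbon bearing the 3,5-bis(silyloxy)phenyl ring (new C3–C3a bond), the only orientation that leaves the positive charge on the benzylic carbon conjugated to a para silyloxy donor; the rhodium-bound enolate then closes through oxygen on that cation (new O1–C2 bond) and frees the catalyst. The one ring formed, the dihydrofuran O1–C2–C3–C3a–C7a, closes 5-exo-trig with respect to the quinone-methide-like C2=C(aryl) cation and enolendo with respect to the nucleophile, and any spirocyclopropane from C-closure is a donor–acceptor cyclopropane that should ring-expand to the same product (Cloke–Wilson rearrangement). The closest known reaction types are the Rh2(OAc)4-catalysed formal [3+2] annulation of cyclic 2-diazo-1,3-diones with vinyl ethers and styrenes and the Mn(OAc)3-mediated annulation of 1,3-diones with stilbenes, whereas a 1,2-diarylalkene as carbenoid acceptor and useful enantiocontrol are both unproven. C3 is fixed in the C–C bond-forming event by the alkene face that the chiral pocket of the four N-phthaloyl-tert-leucinate ligands leaves open, and C2 is fixed relative to C3 because the stepwise closure keeps the two aryl groups of the E-alkene on opposite faces, which is also the thermodynamically preferred arrangement. Regioselectivity rests on the para versus meta placement of the oxygen donors, chemoselectivity for the alkene over the arenes on the bulky silyl groups flanking the activated ring positions and on slow addition of 5 to excess 2, trans selectivity on the E geometry, and only the facial selectivity depends on the catalyst alone. C6 arises as a mixture of epimers, which is harmless because this carbon becomes sp2 in step 4.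

**Step 4**
Reactants: 6 methyl (2S,3S)-3-[3,5-bis(TBSO)phenyl]-2-[4-(TBSO)phenyl]-4-oxo-2,3,4,5,6,7-hexahydrobenzofuran-6-carboxylate
Product: 9 methyl (2S,3S)-3-[3,5-bis(TBSO)phenyl]-4-hydroxy-2-[4-(TBSO)phenyl]-2,3-dihydrobenzofuran-6-carboxylate, via C5 phenylselenide 7 (not isolated), via selenoxide 8 (not isolated)
Conditions: LiN(i-Pr)2 (1.1 equiv), THF, −78 °C; PhSeCl (1.15 equiv), −78 °C; crude, then 30% H2O2 (2.5 equiv), pyridine, CH2Cl2, 0 °C to rt
Reagents that add atoms: none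
Why: Selenoxide syn-elimination: kinetic deprotonation at C5 (alpha prime to the vinylogous ester), selenenylation anti to the C6 ester and hence syn to H6, oxidation, loss of PhSeOH across C5–C6 and enolisation give the phenol, selenenylation at C6 or C7 would converge on the same arene, and C2 and C3 are untouched because nothing present can dehydrogenate the dihydrofuran.

**Step 5**
Reactants: 9 methyl (2S,3S)-3-[3,5-bis(TBSO)phenyl]-4-hydroxy-2-[4-(TBSO)phenyl]-2,3-dihydrobenzofuran-6-carboxylate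
Product: 10 methyl (2S,3S)-3-[3,5-bis(TBSO)phenyl]-4-(TBSO)-2-[4-(TBSO)phenyl]-2,3-dihydrobenzofuran-6-carboxylate
Conditions: TBSCl (1.5 equiv), imidazole (3 equiv), DMF, rt to 40 °C
Reagents that add atoms: tert-butyldimethylsilyl chloride, CC(C)(C)[Si](C)(C)Cl
Why: Standard phenol silylation under a base too weak to touch the C3–H that lies para to the ester.

**Step 6**
Reactants: 10 methyl (2S,3S)-3-[3,5-bis(TBSO)phenyl]-4-(TBSO)-2-[4-(TBSO)phenyl]-2,3-dihydrobenzofuran-6-carboxylate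
Product: 11 {(2S,3S)-3-[3,5-bis(TBSO)phenyl]-4-(TBSO)-2-[4-(TBSO)phenyl]-2,3-dihydrobenzofuran-6-yl}methanol
Conditions: i-Bu2AlH (2.5 equiv), CH2Cl2, −78 to 0 °C; aq. potassium sodium tartrate
Reagents that add atoms: none
Why: Hydride reduction of an aryl methyl ester with i-Bu2AlH goes cleanly to the benzylic alcohol, and aryl silyl ethers and the dihydrobenzofuran are inert at low temperature.

**Step 7**
Reactants: 11 {(2S,3S)-3-[3,5-bis(TBSO)phenyl]-4-(TBSO)-2-[4-(TBSO)phenyl]-2,3-dihydrobenzofuran-6-yl}methanol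
Product: 12 (2S,3S)-3-[3,5-bis(TBSO)phenyl]-4-(TBSO)-2-[4-(TBSO)phenyl]-2,3-dihydrobenzofuran-6-carbaldehyde
Conditions: activated MnO2 (15 equiv), CH2Cl2, rt
Reagents that add atoms: none
Why: Activated MnO2 oxidises benzylic alcohols selectively to aldehydes under neutral heterogeneous conditions without over-oxidation.

**Step 8**
Reactants: 13 diethyl (4-hydroxybenzyl)phosphonate
Product: 14 diethyl [4-(TBSO)benzyl]phosphonate
Conditions: TBSCl (1.2 equiv), imidazole (2.5 equiv), CH2Cl2, rt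
Reagents that add atoms: tert-butyldimethylsilyl chloride, CC(C)(C)[Si](C)(C)Cl
Why: Routine phenol silylation that gives the olefination partner the same fluoride-labile, electron-donating group as the rest of the molecule.

**Step 9**
Reactants: 12 (2S,3S)-3-[3,5-bis(TBSO)phenyl]-4-(TBSO)-2-[4-(TBSO)phenyl]-2,3-dihydrobenzofuran-6-carbaldehyde; 14 diethyl [4-(TBSO)benzyl]phosphonate
Product: 15 (2S,3S)-3-[3,5-bis(TBSO)phenyl]-4-(TBSO)-2-[4-(TBSO)phenyl]-6-[(E)-4-(TBSO)styryl]-2,3-dihydrobenzofuran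
Conditions: 14 (1.3 equiv), KN(SiMe3)2 (1.25 equiv), THF, −78 °C, 30 min; then 12, −78 °C to rt
Reagents that add atoms: none
Why: Horner–Wadsworth–Emmons olefination of an aromatic aldehyde with a benzylic phosphonate is reliably E-selective, and the phosphonate is fully metallated before 12 is added so that no free amide base meets the aryl silyl ethers or the C3–H para to the formyl group.

**Step 10**
Reactants: 15 (2S,3S)-3-[3,5-bis(TBSO)phenyl]-4-(TBSO)-2-[4-(TBSO)phenyl]-6-[(E)-4-(TBSO)styryl]-2,3-dihydrobenzofuran; 5 methyl 4-diazo-3,5-dioxocyclohexane-1-carboxylate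
Product: 16 methyl (2R,3R)-3-UB-2-[4-(TBSO)phenyl]-4-oxo-2,3,4,5,6,7-hexahydrobenzofuran-6-carboxylate (both C6 epimers)
Conditions: Rh2(PTTL)4 (3 mol %, the enantiomer that gives the 2R,3R unit), 5 (3 equiv) added by syringe pump over 10 h, PhF, 4 Å MS, 60 °C
Reagents that add atoms: none
Why: Proposed new method: the carbenoid formal [3+2] annulation of step 3 is repeated on stilbene 15, whose benzofuranyl ring has both oxygens meta to the alkene and whose other ring has the para silyloxy donor, so that attack through the benzofuranyl-bearing carbon (C3–C3a) and 5-exo-trig O-closure on the 4-silyloxybenzylic cation (O1–C2) again follow from polarity, the trans geometry from stepwise closure and the (2R,3R) configuration from the mirror-image ligand set, the resident C2'/C3' centres being too remote to bias the alkene faces; closest known reaction type: Rh2(OAc)4-catalysed annulation of cyclic 2-diazo-1,3-diones with styrenes and vinyl ethers.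

**Step 11**
Reactants: 16 methyl (2R,3R)-3-UB-2-[4-(TBSO)phenyl]-4-oxo-2,3,4,5,6,7-hexahydrobenzofuran-6-carboxylate
Product: 19 methyl (2R,3R)-3-UB-4-hydroxy-2-[4-(TBSO)phenyl]-2,3-dihydrobenzofuran-6-carboxylate, via C5 phenylselenide 17 (not isolated), via selenoxide 18 (not isolated)
Conditions: LiN(i-Pr)2 (1.1 equiv), THF, −78 °C; PhSeCl (1.15 equiv), −78 °C; crude, then 30% H2O2 (2.5 equiv), pyridine, CH2Cl2, 0 °C to rt
Reagents that add atoms: none
Why: The selenoxide syn-elimination and enolisation of step 4 apply unchanged, since the only acidic C–H bonds are those of the new oxocyclohexene ring and the four stereocentres are not involved.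

**Step 12**
Reactants: 19 methyl (2R,3R)-3-UB-4-hydroxy-2-[4-(TBSO)phenyl]-2,3-dihydrobenzofuran-6-carboxylate
Product: 20 methyl (2R,3R)-3-UB-4-(TBSO)-2-[4-(TBSO)phenyl]-2,3-dihydrobenzofuran-6-carboxylate
Conditions: TBSCl (1.5 equiv), imidazole (3 equiv), DMF, rt to 40 °C
Reagents that add atoms: tert-butyldimethylsilyl chloride, CC(C)(C)[Si](C)(C)Cl
Why: Standard phenol silylation, as in step 5.

**Step 13**
Reactants: 20 methyl (2R,3R)-3-UB-4-(TBSO)-2-[4-(TBSO)phenyl]-2,3-dihydrobenzofuran-6-carboxylate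
Product: 21 {(2R,3R)-3-UB-4-(TBSO)-2-[4-(TBSO)phenyl]-2,3-dihydrobenzofuran-6-yl}methanol
Conditions: i-Bu2AlH (2.5 equiv), CH2Cl2, −78 to 0 °C; aq. potassium sodium tartrate
Reagents that add atoms: none
Why: Ester-to-alcohol hydride reduction as in step 6, the ester being the only reducible group.

**Step 14**
Reactants: 21 {(2R,3R)-3-UB-4-(TBSO)-2-[4-(TBSO)phenyl]-2,3-dihydrobenzofuran-6-yl}methanol
Product: 22 (2R,3R)-3-UB-4-(TBSO)-2-[4-(TBSO)phenyl]-2,3-dihydrobenzofuran-6-carbaldehyde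
Conditions: activated MnO2 (15 equiv), CH2Cl2, rt
Reagents that add atoms: none
Why: Selective neutral benzylic oxidation with MnO2, as in step 7.

**Step 15**
Reactants: 22 (2R,3R)-3-UB-4-(TBSO)-2-[4-(TBSO)phenyl]-2,3-dihydrobenzofuran-6-carbaldehyde; 14 diethyl [4-(TBSO)benzyl]phosphonate
Product: 23 (2R,3R)-3-UB-4-(TBSO)-2-[4-(TBSO)phenyl]-6-[(E)-4-(TBSO)styryl]-2,3-dihydrobenzofuran (hepta-O-TBS ether of the target)
Conditions: 14 (1.3 equiv), KN(SiMe3)2 (1.25 equiv), THF, −78 °C, 30 min; then 22, −78 °C to rt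
Reagents that add atoms: none
Why: E-selective Horner–Wadsworth–Emmons olefination with the premetallated phosphonate, as in step 9.

**Step 16**
Reactants: 23 (2R,3R)-3-UB-4-(TBSO)-2-[4-(TBSO)phenyl]-6-[(E)-4-(TBSO)styryl]-2,3-dihydrobenzofuran
Product: 24 (2R,3R)-3-[(2S,3S)-3-(3,5-dihydroxyphenyl)-4-hydroxy-2-(4-hydroxyphenyl)-2,3-dihydrobenzofuran-6-yl]-2-(4-hydroxyphenyl)-6-[(E)-4-hydroxystyryl]-2,3-dihydrobenzofuran-4-ol (CNP0248228.3)
Conditions: Et3N·3HF (15 equiv), THF, rt, argon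
Reagents that add atoms: none
Why: Fluoride-driven cleavage of aryl silyl ethers under nearly neutral conditions avoids both the phenoxide-induced quinone-methide opening and the Lewis-acid ionisation of the C2–O bonds, leaves the stilbene untouched and involves no stereocentre.

**Compound list** (TBSO and UB as defined above)
1 | resveratrol | Oc1ccc(/C=C/c2cc(O)cc(O)c2)cc1 | starting material
2 | (E)-3,4',5-tris(TBSO)stilbene | CC(C)(C)[Si](C)(C)Oc1ccc(/C=C/c2cc(O[Si](C)(C)C(C)(C)C)cc(O[Si](C)(C)C(C)(C)C)c2)cc1 | intermediate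
3 | methyl 3,5-dioxocyclohexane-1-carboxylate | COC(=O)C1CC(=O)CC(=O)C1 | starting material
4 | 4-acetamidobenzenesulfonyl azide | CC(=O)Nc1ccc(cc1)S(=O)(=O)N=[N+]=[N-] | starting material
5 | methyl 4-diazo-3,5-dioxocyclohexane-1-carboxylate | COC(=O)C1CC(=O)C(=[N+]=[N-])C(=O)C1 | intermediate
6 | methyl (2S,3S)-3-[3,5-bis(TBSO)phenyl]-2-[4-(TBSO)phenyl]-4-oxo-2,3,4,5,6,7-hexahydrobenzofuran-6-carboxylate (C6 epimers) | COC(=O)C1CC(=O)C2=C(C1)O[C@H](c1ccc(O[Si](C)(C)C(C)(C)C)cc1)[C@H]2c1cc(O[Si](C)(C)C(C)(C)C)cc(O[Si](C)(C)C(C)(C)C)c1 | intermediate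
7 | 5-(phenylselanyl) derivative of 6 | COC(=O)C1C([Se]c3ccccc3)C(=O)C2=C(C1)O[C@H](c1ccc(O[Si](C)(C)C(C)(C)C)cc1)[C@H]2c1cc(O[Si](C)(C)C(C)(C)C)cc(O[Si](C)(C)C(C)(C)C)c1 | intermediate
8 | selenoxide of 7 | COC(=O)C1C([Se](=O)c3ccccc3)C(=O)C2=C(C1)O[C@H](c1ccc(O[Si](C)(C)C(C)(C)C)cc1)[C@H]2c1cc(O[Si](C)(C)C(C)(C)C)cc(O[Si](C)(C)C(C)(C)C)c1 | intermediate
9 | methyl (2S,3S)-3-[3,5-bis(TBSO)phenyl]-4-hydroxy-2-[4-(TBSO)phenyl]-2,3-dihydrobenzofuran-6-carboxylate | COC(=O)c1cc(O)c2c(c1)O[C@H](c1ccc(O[Si](C)(C)C(C)(C)C)cc1)[C@H]2c1cc(O[Si](C)(C)C(C)(C)C)cc(O[Si](C)(C)C(C)(C)C)c1 | intermediate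
10 | methyl (2S,3S)-3-[3,5-bis(TBSO)phenyl]-4-(TBSO)-2-[4-(TBSO)phenyl]-2,3-dihydrobenzofuran-6-carboxylate | COC(=O)c1cc(O[Si](C)(C)C(C)(C)C)c2c(c1)O[C@H](c1ccc(O[Si](C)(C)C(C)(C)C)cc1)[C@H]2c1cc(O[Si](C)(C)C(C)(C)C)cc(O[Si](C)(C)C(C)(C)C)c1 | intermediate
11 | UB-methanol | OCc1cc(O[Si](C)(C)C(C)(C)C)c2c(c1)O[C@H](c1ccc(O[Si](C)(C)C(C)(C)C)cc1)[C@H]2c1cc(O[Si](C)(C)C(C)(C)C)cc(O[Si](C)(C)C(C)(C)C)c1 | intermediate
12 | UB-carbaldehyde | O=Cc1cc(O[Si](C)(C)C(C)(C)C)c2c(c1)O[C@H](c1ccc(O[Si](C)(C)C(C)(C)C)cc1)[C@H]2c1cc(O[Si](C)(C)C(C)(C)C)cc(O[Si](C)(C)C(C)(C)C)c1 | intermediate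
13 | diethyl (4-hydroxybenzyl)phosphonate | CCOP(=O)(Cc1ccc(O)cc1)OCC | starting material
14 | diethyl [4-(TBSO)benzyl]phosphonate | CCOP(=O)(Cc1ccc(O[Si](C)(C)C(C)(C)C)cc1)OCC | intermediate
15 | (E)-1-UB-2-[4-(TBSO)phenyl]ethene | CC(C)(C)[Si](C)(C)Oc1ccc(/C=C/c2cc(O[Si](C)(C)C(C)(C)C)c3c(c2)O[C@H](c2ccc(O[Si](C)(C)C(C)(C)C)cc2)[C@H]3c2cc(O[Si](C)(C)C(C)(C)C)cc(O[Si](C)(C)C(C)(C)C)c2)cc1 | intermediate
16 | methyl (2R,3R)-3-UB-2-[4-(TBSO)phenyl]-4-oxo-2,3,4,5,6,7-hexahydrobenzofuran-6-carboxylate (C6 epimers) | COC(=O)C1CC(=O)C2=C(C1)O[C@@H](c1ccc(O[Si](C)(C)C(C)(C)C)cc1)[C@@H]2c1cc(O[Si](C)(C)C(C)(C)C)c2c(c1)O[C@H](c1ccc(O[Si](C)(C)C(C)(C)C)cc1)[C@H]2c1cc(O[Si](C)(C)C(C)(C)C)cc(O[Si](C)(C)C(C)(C)C)c1 | intermediate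
17 | 5-(phenylselanyl) derivative of 16 | COC(=O)C1C([Se]c3ccccc3)C(=O)C2=C(C1)O[C@@H](c1ccc(O[Si](C)(C)C(C)(C)C)cc1)[C@@H]2c1cc(O[Si](C)(C)C(C)(C)C)c2c(c1)O[C@H](c1ccc(O[Si](C)(C)C(C)(C)C)cc1)[C@H]2c1cc(O[Si](C)(C)C(C)(C)C)cc(O[Si](C)(C)C(C)(C)C)c1 | intermediate
18 | selenoxide of 17 | COC(=O)C1C([Se](=O)c3ccccc3)C(=O)C2=C(C1)O[C@@H](c1ccc(O[Si](C)(C)C(C)(C)C)cc1)[C@@H]2c1cc(O[Si](C)(C)C(C)(C)C)c2c(c1)O[C@H](c1ccc(O[Si](C)(C)C(C)(C)C)cc1)[C@H]2c1cc(O[Si](C)(C)C(C)(C)C)cc(O[Si](C)(C)C(C)(C)C)c1 | intermediate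
19 | methyl (2R,3R)-3-UB-4-hydroxy-2-[4-(TBSO)phenyl]-2,3-dihydrobenzofuran-6-carboxylate | COC(=O)c1cc(O)c2c(c1)O[C@@H](c1ccc(O[Si](C)(C)C(C)(C)C)cc1)[C@@H]2c1cc(O[Si](C)(C)C(C)(C)C)c2c(c1)O[C@H](c1ccc(O[Si](C)(C)C(C)(C)C)cc1)[C@H]2c1cc(O[Si](C)(C)C(C)(C)C)cc(O[Si](C)(C)C(C)(C)C)c1 | intermediate
20 | methyl (2R,3R)-3-UB-4-(TBSO)-2-[4-(TBSO)phenyl]-2,3-dihydrobenzofuran-6-carboxylate | COC(=O)c1cc(O[Si](C)(C)C(C)(C)C)c2c(c1)O[C@@H](c1ccc(O[Si](C)(C)C(C)(C)C)cc1)[C@@H]2c1cc(O[Si](C)(C)C(C)(C)C)c2c(c1)O[C@H](c1ccc(O[Si](C)(C)C(C)(C)C)cc1)[C@H]2c1cc(O[Si](C)(C)C(C)(C)C)cc(O[Si](C)(C)C(C)(C)C)c1 | intermediate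
21 | {(2R,3R)-3-UB-4-(TBSO)-2-[4-(TBSO)phenyl]-2,3-dihydrobenzofuran-6-yl}methanol | OCc1cc(O[Si](C)(C)C(C)(C)C)c2c(c1)O[C@@H](c1ccc(O[Si](C)(C)C(C)(C)C)cc1)[C@@H]2c1cc(O[Si](C)(C)C(C)(C)C)c2c(c1)O[C@H](c1ccc(O[Si](C)(C)C(C)(C)C)cc1)[C@H]2c1cc(O[Si](C)(C)C(C)(C)C)cc(O[Si](C)(C)C(C)(C)C)c1 | intermediate
22 | (2R,3R)-3-UB-4-(TBSO)-2-[4-(TBSO)phenyl]-2,3-dihydrobenzofuran-6-carbaldehyde | O=Cc1cc(O[Si](C)(C)C(C)(C)C)c2c(c1)O[C@@H](c1ccc(O[Si](C)(C)C(C)(C)C)cc1)[C@@H]2c1cc(O[Si](C)(C)C(C)(C)C)c2c(c1)O[C@H](c1ccc(O[Si](C)(C)C(C)(C)C)cc1)[C@H]2c1cc(O[Si](C)(C)C(C)(C)C)cc(O[Si](C)(C)C(C)(C)C)c1 | intermediate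
23 | hepta-O-TBS ether of the target | CC(C)(C)[Si](C)(C)Oc1ccc(/C=C/c2cc(O[Si](C)(C)C(C)(C)C)c3c(c2)O[C@@H](c2ccc(O[Si](C)(C)C(C)(C)C)cc2)[C@@H]3c2cc(O[Si](C)(C)C(C)(C)C)c3c(c2)O[C@H](c2ccc(O[Si](C)(C)C(C)(C)C)cc2)[C@H]3c2cc(O[Si](C)(C)C(C)(C)C)cc(O[Si](C)(C)C(C)(C)C)c2)cc1 | intermediate
24 | CNP0248228.3, (2R,3R,2'S,3'S) | Oc1ccc(/C=C/c2cc(O)c3c(c2)O[C@@H](c2ccc(O)cc2)[C@@H]3c2cc(O)c3c(c2)O[C@H](c2ccc(O)cc2)[C@H]3c2cc(O)cc(O)c2)cc1 | target

**Step count**
Total steps: 16.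
Longest linear sequence: 14 (step 1 or 2, then steps 3–7 and 9–16; step 8 is a side branch).

**Steps most likely to fail**

Step 3. The facial selectivity of the carbenoid addition may be poor. The carbenoid may also be lost to attack on the electron-rich arenes, ring contraction or dimerisation before the hindered 1,2-diarylalkene reacts. Fallback: the same two bonds are made by the known oxidative radical annulation, followed by resolution.
- Dione 3 and stilbene 2 with Mn(OAc)3·2H2O (2.2 equiv) in AcOH at 70 °C should give the racemic trans product, that is 6 together with the mirror-image annulation product ent-6 F1.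
- The electrophilic dione radical adds so as to leave the para-silyloxybenzylic radical, which is the one most readily oxidised to the cation that oxygen captures.
- The racemate is carried through the conditions of step 4 (selenide ent-7 F2, selenoxide ent-8 F3) to 9 and the mirror-image phenol ent-9 F4.
- The two phenols are separated by preparative chromatography on a chiral stationary phase, and the route is rejoined at 9.

Step 10. Capture of the carbenoid by the much larger stilbene may be slow, and catalyst control over the alkene faces may erode. Fallback: dione 3 and enantiopure stilbene 15 are annulated with Mn(OAc)3·2H2O in AcOH at 70 °C.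
- The reaction should give 16 together with the (2S,3S,2'S,3'S) annulation product 2,3-epi-16 F5.
- The mixture is taken through the conditions of step 11 (selenide 2,3-epi-17 F6, selenoxide 2,3-epi-18 F7).
- This removes the C6 epimers and leaves only 19 and the diastereomeric phenol 2,3-epi-19 F8.
- These are diastereomers and are separated by ordinary chromatography, and the route is rejoined at 19.

Step 4. Proton exchange during selenenylation may cause incomplete or double selenenylation, and peroxyseleninic species may over-oxidise the nascent electron-rich phenol. Fallback: strong base and peroxide are avoided, and aromatisation and protection are merged.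
- Compound 6 is enolsilylated with TBSOTf and Et3N in CH2Cl2 at 0 °C to the cross-conjugated silyloxydiene F9.
- DDQ (1.05 equiv) in CH2Cl2 at 0 °C then takes hydride from C6 and a proton from C7.
- This gives the aryl silyl ether directly, so the route is rejoined at 10 and step 5 is dropped.
- The low temperature and single equivalent of quinone guard against dehydrogenation of the dihydrofuran.

**Further compounds**
F1 | step 3 | ent-6, methyl (2R,3R)-3-[3,5-bis(TBSO)phenyl]-2-[4-(TBSO)phenyl]-4-oxo-2,3,4,5,6,7-hexahydrobenzofuran-6-carboxylate (C6 epimers) | COC(=O)C1CC(=O)C2=C(C1)O[C@@H](c1ccc(O[Si](C)(C)C(C)(C)C)cc1)[C@@H]2c1cc(O[Si](C)(C)C(C)(C)C)cc(O[Si](C)(C)C(C)(C)C)c1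
F2 | step 3 | ent-7, 5-(phenylselanyl) derivative of F1 | COC(=O)C1C([Se]c3ccccc3)C(=O)C2=C(C1)O[C@@H](c1ccc(O[Si](C)(C)C(C)(C)C)cc1)[C@@H]2c1cc(O[Si](C)(C)C(C)(C)C)cc(O[Si](C)(C)C(C)(C)C)c1
F3 | step 3 | ent-8, selenoxide of F2 | COC(=O)C1C([Se](=O)c3ccccc3)C(=O)C2=C(C1)O[C@@H](c1ccc(O[Si](C)(C)C(C)(C)C)cc1)[C@@H]2c1cc(O[Si](C)(C)C(C)(C)C)cc(O[Si](C)(C)C(C)(C)C)c1
F4 | step 3 | ent-9, methyl (2R,3R)-3-[3,5-bis(TBSO)phenyl]-4-hydroxy-2-[4-(TBSO)phenyl]-2,3-dihydrobenzofuran-6-carboxylate | COC(=O)c1cc(O)c2c(c1)O[C@@H](c1ccc(O[Si](C)(C)C(C)(C)C)cc1)[C@@H]2c1cc(O[Si](C)(C)C(C)(C)C)cc(O[Si](C)(C)C(C)(C)C)c1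
F5 | step 10 | 2,3-epi-16, methyl (2S,3S)-3-UB-2-[4-(TBSO)phenyl]-4-oxo-2,3,4,5,6,7-hexahydrobenzofuran-6-carboxylate (C6 epimers) | COC(=O)C1CC(=O)C2=C(C1)O[C@H](c1ccc(O[Si](C)(C)C(C)(C)C)cc1)[C@H]2c1cc(O[Si](C)(C)C(C)(C)C)c2c(c1)O[C@H](c1ccc(O[Si](C)(C)C(C)(C)C)cc1)[C@H]2c1cc(O[Si](C)(C)C(C)(C)C)cc(O[Si](C)(C)C(C)(C)C)c1
F6 | step 10 | 2,3-epi-17, 5-(phenylselanyl) derivative of F5 | COC(=O)C1C([Se]c3ccccc3)C(=O)C2=C(C1)O[C@H](c1ccc(O[Si](C)(C)C(C)(C)C)cc1)[C@H]2c1cc(O[Si](C)(C)C(C)(C)C)c2c(c1)O[C@H](c1ccc(O[Si](C)(C)C(C)(C)C)cc1)[C@H]2c1cc(O[Si](C)(C)C(C)(C)C)cc(O[Si](C)(C)C(C)(C)C)c1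
F7 | step 10 | 2,3-epi-18, selenoxide of F6 | COC(=O)C1C([Se](=O)c3ccccc3)C(=O)C2=C(C1)O[C@H](c1ccc(O[Si](C)(C)C(C)(C)C)cc1)[C@H]2c1cc(O[Si](C)(C)C(C)(C)C)c2c(c1)O[C@H](c1ccc(O[Si](C)(C)C(C)(C)C)cc1)[C@H]2c1cc(O[Si](C)(C)C(C)(C)C)cc(O[Si](C)(C)C(C)(C)C)c1
F8 | step 10 | 2,3-epi-19, methyl (2S,3S)-3-UB-4-hydroxy-2-[4-(TBSO)phenyl]-2,3-dihydrobenzofuran-6-carboxylate | COC(=O)c1cc(O)c2c(c1)O[C@H](c1ccc(O[Si](C)(C)C(C)(C)C)cc1)[C@H]2c1cc(O[Si](C)(C)C(C)(C)C)c2c(c1)O[C@H](c1ccc(O[Si](C)(C)C(C)(C)C)cc1)[C@H]2c1cc(O[Si](C)(C)C(C)(C)C)cc(O[Si](C)(C)C(C)(C)C)c1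
F9 | step 4 | methyl (2S,3S)-3-[3,5-bis(TBSO)phenyl]-4-(TBSO)-2-[4-(TBSO)phenyl]-2,3,6,7-tetrahydrobenzofuran-6-carboxylate (C6 epimers) | COC(=O)C1C=C(O[Si](C)(C)C(C)(C)C)C2=C(C1)O[C@H](c1ccc(O[Si](C)(C)C(C)(C)C)cc1)[C@H]2c1cc(O[Si](C)(C)C(C)(C)C)cc(O[Si](C)(C)C(C)(C)C)c1
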